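If the peaks of starting material and target both stop moving while starting material is still there, I ask how long the flask worked and count that time in lifetimes.

all flasks: catalyst 0.52 mol%; added ligand 0.58 mM

| flask | starting material | reagent | second substrate | temperature | remark | time |
|---|---|---|---|---|---|---|
| alder | 0.054 M | 2 equiv | 1 equiv | −20 °C | run made earlier |  |
| maple | 0.11 M | 2 equiv | 1 equiv | −20 °C | run made earlier |  |
| theta | 0.054 M (fed, over 25 s) | 2.00 equiv | 1.00 equiv | −20 °C | all else is in the flask from the start; the feed brings no volume worth counting | 2.0 min |
| zeta | 0.054 M | 2.00 equiv (fed, over 25 s) | 1.00 equiv | −20 °C | all else is in the flask from the start; the feed brings no volume worth counting | 2.0 min |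
| beta | 0.054 M (fed, over 25 s) | 2.00 equiv | 1.00 equiv |  | the addition at −40 °C, then warmed to −20 °C; the feed brings no volume worth counting | 2.0 min |
| gamma | 0.054 M (fed, over 6.0 s) | 2.00 equiv | 1.00 equiv | −20 °C | all else is in the flask from the start; the feed brings no volume worth counting | 2.0 min |
| delta | 0.054 M | 2.00 equiv | 1.00 equiv | −20 °C | everything together at the start | 2.0 min |
| alpha | 0.054 M | 2.00 equiv | 1.00 equiv |  | everything together at the start at −40 °C, warmed to −20 °C at 25 s | 2.0 min |

| run | time / s | target / % | starting material / % |
|---|---|---|---|
| alder | 20.0 | 62.5 | 37.3 |
| alder | 40.0 | 65.6 | 34.8 |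
| alder | 60.0 | 66.0 | 32.3 |
| alder | 80.0 | 66.3 | 31.0 |
| alder | 90.0 | 69.2 | 30.9 |
| alder | 120 | 66.8 | 34.5 |
| maple | 10.0 | 82.5 | 19.7 |
| maple | 12.0 | 80.7 | 17.9 |

(standard deviation of a reading: 1 percentage point)

- the earlier runs do not show what temperature does; that part of a forecast is a guess

* the flask with the highest amount of target, in percent of the starting material charged ("all alike" if they lie within 1.5 percentage points) (theta / zeta / beta / gamma / delta / alpha / all alike)
* final target, as a percentage of the starting material charged, in theta
* final target, as a percentage of the starting material charged, in zeta
* final target, as a percentage of the starting material charged, in beta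
* final target, as a percentage of the starting material charged, in gamma
* final target, as a percentage of the starting material charged, in delta
* final target, as a percentage of the starting material charged, in alpha

In alder the readings stay level from the third on, at a mean of 32.2% starting material and 67.1% target, and these two means add up to about the charge. Maple, at twice the concentration and the same loading of catalyst, reads 17.9% starting material after 12.0 s, below that plateau, which does not fit a fixed count of turnovers per catalyst. I read this as something running down on a clock, and I call the working lifetime τ, the time in which the drive still to come falls by a factor e. I estimate it from the exposure E in the alder readings, taking the drive to fall exponentially: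

E = ln(c(starting material, charged) / c(starting material, left))

E at the plateau = 1.13; E at 20.0 s = 0.986

τ = t / ln(E plateau / (E plateau − E at t)) = 9.82 s

One extreme is everything at once: delta repeats alder, near 67.1%. The other, in this reckoning, is a feed many lifetimes long, where a late portion meets a faded drive and the target tends to nil. Theta's feed lasts 2.55 lifetimes and gamma's 0.611, so they lie between. A portion entering at time s meets exp(−s/τ) of the drive, and the average over the feed is

f = (τ/t_f)(1 − exp(−t_f/τ))

theta: f = 36.2%, target near 24.3%

gamma: f = 74.8%, target near 50.2%

This supposes that the fed species does not carry the clock. If the clock is the reagent's, zeta stays near delta; if it is the catalyst's, zeta sinks like theta. I do not part these two from alder and maple, and the earlier runs do not show what temperature does, so I leave zeta, beta and alpha open.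

The forecast names alpha as best, with 33% for theta, 38% for zeta, 58% for beta, 57% for gamma, 67% for delta and 69% for alpha, holding that “Feed added late meets dead catalyst”, and its theta stands above mine and its gamma above mine.

The flasks give 28.6% in theta, 71.4% in zeta, 58.8% in beta, 46.0% in gamma, 67.6% in delta and 77.5% in alpha, so alpha holds the most.

    starting material + reagent + catalyst → catalyst + target (k = 16100 M⁻² s⁻¹, Ea = 23.0 kJ mol⁻¹)
    second substrate + reagent + catalyst → catalyst + second product (k = 19700 M⁻² s⁻¹, Ea = 8.00 kJ mol⁻¹)
    catalyst + added ligand ⇌ idle complex (K = 4740 M⁻¹, k = 520 M⁻¹ s⁻¹, Ea = 38.0 kJ mol⁻¹, ΔH = 33.0 kJ mol⁻¹)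
    2 reagent → homo dimer (k = 1.04 M⁻¹ s⁻¹, Ea = 43.0 kJ mol⁻¹)
    (constants at −20 °C)

Scaled on delta's 67.6%, τ puts theta at 24.5% against 28.6%, and gamma at 50.6% against 46.0%. Zeta, with the reagent fed, reaches 71.4%, so the clock reads as the reagent's: theta ends with reagent, the limiting reagent, at 0% and with catalyst at 34.7% beside 65.3% idle complex, the same 34.7% and 65.3% as in zeta. Without the path from two reagent to homo dimer, the gap between alpha and theta shrinks from 49 percentage points to 1.8 points.

(The runs are simulated with constants of no real substance; the scatter is artificial.)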